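**Retrosynthetic overview**

1. Candidone ⇐ (2S)-7-hydroxy-5-methoxy-8-prenylflavanone by O-methylation of its only free phenol.
2. That flavanone ⇐ one-pot union of benzaldehyde, a 1,1-dimethoxy-3-silyloxybutadiene and its 4-prenyl homologue: an asymmetric Mukaiyama aldol sets C2, then Me3SiOTf closes ring C as a 2-methoxy-4-silyloxydihydropyrylium ion and the prenylated diene is annulated onto it ([4+2], loss of methanol) to give aromatic ring A.
3. Both dienes ⇐ 4,4-dimethoxybut-3-en-2-one by enol silylation, one of them after α'-prenylation with prenyl bromide.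
4. 4,4-Dimethoxybut-3-en-2-one ⇐ acetyl chloride + 1,1-dichloroethene (acylation, loss of HCl), then NaOMe.
5. Ring order: ring B arrives with benzaldehyde; ring C and then ring A form in the same operation, and the acyclic partners carry in every ring-A substituent (5-OMe, 7-O, 8-prenyl).

Assumption: (S)-BINOL/Ti(OiPr)4 sends the diene to the Si face of benzaldehyde, as in related BINOL–titanium aldol and allylation reactions; if the sense proves opposite, (R)-BINOL is used. LiN(iPr)2 is used as the commercial solution.

**Route**

Step 1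
Reactants: 1 acetyl chloride; 2 1,1-dichloroethene
Product: 4 4,4-dichlorobut-3-en-2-one, via 4,4,4-trichlorobutan-2-one 3 (not isolated)
Conditions: AlCl3 (1.1 equiv), CH2Cl2, 0 → 20 °C; ice–water; steam distillation
Reagents that add atoms: none
Why: Friedel–Crafts-type acylation of an alkene, in which the acylium ion adds to the CH2 terminus of 2 and chloride caps the chlorine-stabilised cation to give 3, which loses HCl on steam distillation to the conjugated dichlorovinyl ketone (no stereocentre).

Step 2
Reactants: 4 4,4-dichlorobut-3-en-2-one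
Product: 5 4,4-dimethoxybut-3-en-2-one
Conditions: NaOMe (2.1 equiv), MeOH, 0 → 23 °C; distil
Reagents that add atoms: sodium methoxide, [Na+].[O-]C
Why: Twofold vinylic nucleophilic substitution (addition–elimination) of methoxide at the β-carbon of the β,β-dichloroenone gives the acylketene dimethyl acetal.

Step 3
Reactants: 5 4,4-dimethoxybut-3-en-2-one
Product: 6 1,1-dimethoxy-3-(trimethylsilyloxy)buta-1,3-diene
Conditions: LiN(iPr)2, THF, −78 °C; Me3SiCl, −78 → 0 °C; distil
Reagents that add atoms: chlorotrimethylsilane, C[Si](C)(C)Cl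
Why: Kinetic deprotonation of the methyl ketone and O-silylation (silyl enol ether formation) gives the Brassard-type 1,1-dialkoxy-3-silyloxy diene.

Step 4
Reactants: 5 4,4-dimethoxybut-3-en-2-one; 7 1-bromo-3-methylbut-2-ene (prenyl bromide)
Product: 8 1,1-dimethoxy-7-methylocta-1,6-dien-3-one, (MeO)2C=CH–C(=O)–CH2–CH2–CH=CMe2
Conditions: LiN(iPr)2, THF, −78 °C; then 7, −78 → 0 °C
Reagents that add atoms: none
Why: Kinetic α'-enolate alkylation (SN2 at the primary allylic carbon), as in α'-alkylations of vinylogous esters; the methyl group is the only enolisable position.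

Step 5
Reactants: 8 1,1-dimethoxy-7-methylocta-1,6-dien-3-one
Product: 9 1,1-dimethoxy-7-methyl-3-(trimethylsilyloxy)octa-1,3,6-triene (3Z/3E mixture; the geometry is lost later)
Conditions: LiN(iPr)2, THF, −78 °C; Me3SiCl, −78 → 0 °C; distil
Reagents that add atoms: chlorotrimethylsilane, C[Si](C)(C)Cl
Why: Silyl enol ether formation by kinetic deprotonation of the only α-CH2 gives the 4-substituted Brassard-type diene.

Step 6
Reactants: 10 benzaldehyde; 6 1,1-dimethoxy-3-(trimethylsilyloxy)buta-1,3-diene; 9 1,1-dimethoxy-7-methyl-3-(trimethylsilyloxy)octa-1,3,6-triene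
Product: 14 (2S)-7-hydroxy-5-methoxy-8-(3-methylbut-2-enyl)-2-phenylchroman-4-one, via aldol silyl ether 11 (not isolated), via dihydropyrylium triflate 12 (not isolated), via aryl silyl ether 13 (not isolated)
Conditions: (i) 10 (1.1 equiv), 6 (1.0 equiv), Ti(OiPr)4 (10 mol %), (S)-BINOL (20 mol %), Et2O, −20 °C; evaporate; (ii) 9 (1.5 equiv), 2,6-di-tert-butyl-4-methylpyridine (3.5 equiv), Me3SiOTf (3 equiv), CH2Cl2, −78 → −20 °C; (iii) aq. NaHCO3; citric acid, MeOH, 23 °C
Reagents that add atoms: none
Why: Proposed new method: stage (i) is a BINOL–titanium Mukaiyama aldol (the first half of a hetero-Diels–Alder reaction) in which the CH2 terminus of 6 adds to the Si face of benzaldehyde and so sets C2 as S in 11; in stage (ii) Me3SiOTf silylates the vinylogous-carbonate carbonyl of 11, the silyl ether oxygen closes onto the dialkoxycarbenium carbon and Me3SiOMe leaves (ring C, cation 12, C2–O bond never broken), the enol-silane terminus of 9 adds to C6 of 12, the ring C silyl enol ether so formed attacks the 1,1-dimethoxy-3-silyloxyallyl cation of the side chain (ring A), and two Me3SiOTf/base-mediated losses of methanol aromatise to 13, which is desilylated on work-up; the closest known reaction types are Keck-type BINOL–titanium reactions of siloxydienes with benzaldehyde, Me3SiOTf-generated 4-silyloxypyrylium ions that accept silyl enol ethers at C2, Noyori-type silyl ether/acetal exchange and Brassard-diene benzannulations.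

Step 7
Reactants: 14 (2S)-7-hydroxy-5-methoxy-8-(3-methylbut-2-enyl)-2-phenylchroman-4-one
Product: 15 candidone, (2S)-5,7-dimethoxy-8-(3-methylbut-2-enyl)-2-phenylchroman-4-one
Conditions: Me3SiCHN2, iPr2NEt, MeCN/MeOH 9:1, 23 °C
Reagents that add atoms: (trimethylsilyl)diazomethane, C[Si](C)(C)C=[N+]=[N-]
Why: Diazoalkane O-methylation of the acidic 7-phenol under essentially non-basic conditions, so the flavanone cannot open to the chalcone and C2 stays S; ketone and prenyl alkene are inert.

**Compound list**

1 | acetyl chloride | CC(=O)Cl | starting material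
2 | 1,1-dichloroethene | C=C(Cl)Cl | starting material
3 | 4,4,4-trichlorobutan-2-one | CC(=O)CC(Cl)(Cl)Cl | intermediate
4 | 4,4-dichlorobut-3-en-2-one | CC(=O)C=C(Cl)Cl | intermediate
5 | 4,4-dimethoxybut-3-en-2-one | CC(=O)C=C(OC)OC | intermediate
6 | 1,1-dimethoxy-3-(trimethylsilyloxy)buta-1,3-diene | COC(OC)=CC(=C)O[Si](C)(C)C | intermediate
7 | 1-bromo-3-methylbut-2-ene (prenyl bromide) | CC(C)=CCBr | starting material
8 | 1,1-dimethoxy-7-methylocta-1,6-dien-3-one | COC(OC)=CC(=O)CCC=C(C)C | intermediate
9 | 1,1-dimethoxy-7-methyl-3-(trimethylsilyloxy)octa-1,3,6-triene (3Z/3E mixture) | COC(OC)=CC(O[Si](C)(C)C)=CCC=C(C)C | intermediate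
10 | benzaldehyde | O=Cc1ccccc1 | starting material
11 | (5S)-1,1-dimethoxy-5-phenyl-5-(trimethylsilyloxy)pent-1-en-3-one | C[Si](C)(C)O[C@H](c1ccccc1)CC(=O)C=C(OC)OC | intermediate
12 | (2S)-6-methoxy-2-phenyl-4-(trimethylsilyloxy)-2,3-dihydropyrylium triflate (O1=C6 oxocarbenium, C4=C5 silyl enol ether) | COC1=[O+][C@H](c2ccccc2)CC(O[Si](C)(C)C)=C1.[O-]S(=O)(=O)C(F)(F)F | intermediate
13 | (2S)-5-methoxy-8-(3-methylbut-2-enyl)-2-phenyl-7-(trimethylsilyloxy)chroman-4-one | C[Si](C)(C)Oc1cc(OC)c2c(c1CC=C(C)C)O[C@H](c1ccccc1)CC2=O | intermediate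
14 | (2S)-7-hydroxy-5-methoxy-8-(3-methylbut-2-enyl)-2-phenylchroman-4-one | Oc1cc(OC)c2c(c1CC=C(C)C)O[C@H](c1ccccc1)CC2=O | intermediate
15 | candidone, (2S)-5,7-dimethoxy-8-(3-methylbut-2-enyl)-2-phenylchroman-4-one | COc1cc(OC)c2c(c1CC=C(C)C)O[C@H](c1ccccc1)CC2=O | target

**Totals**

Total step count: 7. Longest linear sequence: 6 (steps 1, 2, 4, 5, 6, 7); step 3 is the side branch.

**The three steps most likely to fail**

Step 6 is the main risk. The cascade is untested; the facial selectivity of the aldol stage is taken by analogy; and during aromatisation the exocyclic loss of methanol at the ring-fusion carbon has to beat opening of ring C. The fallback sets out from 10 and 6 and comes back at 14. The aldol stage is run alone and quenched with CF3CO2H, so that 11 cyclises to (2S)-6-methoxy-2-phenyl-2,3-dihydro-4H-pyran-4-one F1, which is isolated and checked for enantiomeric purity. F1 and 9 are then joined with only catalytic Me3SiOTf at −78 °C (vinylogous Mukaiyama addition–elimination at C6) to give (2S)-6-(1,1-dimethoxy-7-methyl-3-oxoocta-1,6-dien-4-yl)-2-phenyl-2,3-dihydro-4H-pyran-4-one F2. Ring A is closed separately with DBU in MeCN at 23 °C: γ-deprotonation, intramolecular addition–elimination at the ketene acetal carbon, loss of methanol and tautomerisation give 14. This gives up the one-pot cationic cascade for a stepwise sequence with an anionic ring closure.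

Step 4 is the second risk. The lithium enolate of the acylketene acetal 5 may self-condense or be dialkylated. The fallback sets out from 6 and 10 and comes back at 14, bringing the prenyl group in late by rearrangement instead of early by alkylation. Step 6 is run with a second portion of 6 in place of 9; through 11 and 12 this gives (2S)-5-methoxy-2-phenyl-7-(trimethylsilyloxy)chroman-4-one F3 and, after work-up, (2S)-7-hydroxy-5-methoxy-2-phenylchroman-4-one (alpinetin) F4. O-Allylation with tert-butyl 2-methylbut-3-en-2-yl carbonate and Pd(PPh3)4 in THF at 0 °C gives the tertiary ether (2S)-5-methoxy-7-(2-methylbut-3-en-2-yloxy)-2-phenylchroman-4-one F5. Its aromatic Claisen rearrangement in toluene at 110 °C moves the C5 unit to C8 as a prenyl group and gives 14; the C6 isomer is removed by chromatography.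

Step 7 is the third risk. The diazoalkane methylation may be slow, and any basic alternative risks chalcone formation and loss of the C2 configuration. The fallback sets out from 8 and comes back at 15, placing the methyl group before ring A is built. The potassium enolate of 8 (KN(SiMe3)2, THF/DMPU, −78 °C) is O-methylated with MeOTf to give 1,1,3-trimethoxy-7-methylocta-1,3,6-triene F6. F6 replaces 9 in step 6; the enol ether oxygen stays on C7 through the annulation and 15 forms directly through 11 and 12, so no phenol has to be methylated.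

**Further compounds**

F1 | step 6 | (2S)-6-methoxy-2-phenyl-2,3-dihydro-4H-pyran-4-one | COC1=CC(=O)C[C@@H](c2ccccc2)O1
F2 | step 6 | (2S)-6-(1,1-dimethoxy-7-methyl-3-oxoocta-1,6-dien-4-yl)-2-phenyl-2,3-dihydro-4H-pyran-4-one (side-chain centre unassigned) | COC(OC)=CC(=O)C(CC=C(C)C)C1=CC(=O)C[C@@H](c2ccccc2)O1
F3 | step 4 | (2S)-5-methoxy-2-phenyl-7-(trimethylsilyloxy)chroman-4-one | C[Si](C)(C)Oc1cc(OC)c2c(c1)O[C@H](c1ccccc1)CC2=O
F4 | step 4 | (2S)-7-hydroxy-5-methoxy-2-phenylchroman-4-one (alpinetin) | Oc1cc(OC)c2c(c1)O[C@H](c1ccccc1)CC2=O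
F5 | step 4 | (2S)-5-methoxy-7-(2-methylbut-3-en-2-yloxy)-2-phenylchroman-4-one | C=CC(C)(C)Oc1cc(OC)c2c(c1)O[C@H](c1ccccc1)CC2=O
F6 | step 7 | 1,1,3-trimethoxy-7-methylocta-1,3,6-triene | COC(OC)=CC(OC)=CCC=C(C)C
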